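**Target:** (13R)-9α,13-epoxy-7β-hydroxy-6-oxolabdan-15,16-olide, (5S,7R,8R,9R,10S,13R), compound 26.

## Analysis of the target

Labdane numbering is used throughout: ring A is C1–C5 and C10, ring B is C5–C10, ring C is the oxolane O–C9–C11–C12–C13, ring D is the lactone C13–C14–C15(=O)–O–C16; C17 is the methyl on C8 and C20 the methyl on C10. The target is a trans-decalin with a spiro centre at C9 that joins ring B to ring C, and a second spiro centre at C13 that joins ring C to ring D. Five of the six stereocentres sit on the decalin: H5 is α and C20 β, and on ring B the C7 hydroxyl and C17 are equatorial, whereas the C9 oxygen is axial (α) and C11 equatorial. This is the opposite of what carbon-nucleophile addition to a C9 ketone gives. C13 is four bonds from the nearest ring stereocentre and its two ring D arms (CH2–O and CH2–C=O) are almost the same size, so the substrate cannot control it. The sensitive groups are the α-ketol (C5 and C7 can epimerise and the ketol can transpose), the β-alkoxy lactone (base can open ring C by retro-oxa-Michael reaction and scramble C13) and the tertiary C9 ether next to the quaternary C10 (cationic conditions invite methyl migration). The C6 carbonyl is unusually hindered because any axial β-substituent there is 1,3-diaxial to both C20 and the axial C4 methyl. The strategy rests on ring B: it carries oxygen at C6 and C9 in a 1,4-relation, and C9 lies between the methyl-bearing C8 and C10. That is the substitution pattern of 2,6-dimethyl-1,4-benzoquinone (5), so one cycloaddition on 5 with the silyloxy diene 4 supplies ring A, both ring B oxygens, both methyl-bearing carbons and the quaternary C10.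

## Retrosynthetic reasoning

**C7.** Target 26 is traced to its C7 epimer 25, and 25 to the 7-deoxy ketolactone 22 by cutting the C7–O bond. Oxidation of the C6 enol derivative puts oxygen on the less hindered α-face, so the forward plan accepts the axial alcohol and then lets the ketol equilibrate to the equatorial 7β-isomer. This comes last because every earlier organometallic step would destroy a ketol.

**Ring D.** In 22 the C15 carbonyl and the C6 carbonyl are both taken back to alcohols, which gives triol 21. The forward oxidation has to pick the unhindered C15 carbinol before the neopentyl C16 carbinol so that the lactone carbonyl ends at C15; the C6 alcohol is oxidised in the same operation.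

**Ring C and C13.** The O–C13 bond of 21 is cut to give epoxy diol 19, in which the C9 hydroxyl opens a C13–C16 epoxide at its tertiary carbon with inversion. This turns the C13 problem into the facial selectivity of an epoxidation of the 1,1-disubstituted alkene in 18, and the homoallylic C15 hydroxyl lets a chiral metal catalyst decide that face. Closing ring C by oxa-Michael addition to a butenolide was not chosen because nothing would differentiate the two C13 epimers.

**C11–C12.** Compound 18 is cut between C11 and C12 into spiro-epoxide 15 and the five-carbon alcohol 16, used as its dianion 17. The anion is a 2-substituted allyl unit with identical ends, so there is no regiochemical issue, and the C9–O bond, already in the axial orientation, is not touched.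

**C9.** Epoxide 15 comes from the exocyclic alkene 14 and this from ketone 13. Peracid attack from the α-face, away from the axial C20, places oxygen α and C11 β.

**Ring B adjustment.** Ketone 13 is traced through silyl ether 11 and allylic alcohol 10 to the trans ene-dione 9. The two carbonyls are told apart at the ene-dione stage, where C6 has C–H on both flanks and C9 has none. In the saturated dione both are hindered to a similar degree, and a ketal at C6 would have to carry an axial oxygen against two axial methyls. C6 is therefore reduced and silylated; one hydrogenation then removes the C7=C8 bond and the ring A enol triflate.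

**C5.** Compound 9 is the C5 epimer of the cis enol triflate 7, itself made from cycloadduct 6 by exchanging the enol silane for a triflate. Since the stability of trans over cis is not assured for an ene-dione with a C4 gem-dimethyl group, the forward step goes through the planar silyl dienol ether 8 and protonates C5 from the face opposite C20.

**Ring A.** Adduct 6 is cut at C1–C10 and C4–C5 into quinone 5 and diene 4, the key disconnection. Diene 4 comes in one step from ketone 1 and silyl triflate 2 through the kinetic dienolate 3.

## Alternatives that were turned down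

**Alternative 1:** Ring D is cut at the C15–O–C16 unit and traced to the prochiral spiro-cyclobutanone A1. In the forward step a cyclohexanone-monooxygenase-type flavin enzyme inserts oxygen next to the carbonyl and gives the Δ5 spiro-lactone A2.
- For: one protecting-group-free operation makes ring D and sets C13 under catalyst control. On this point it is stronger than the chosen route, which needs steps 11 to 13 for the same result.
- Against: the enzyme pocket is tuned to small ketones and A1 holds a bulky decalin directly beside the reacting ring. A1 is already chiral, so the two insertion modes are diastereomeric and the substrate may override the enzyme. The cyclobutanone must first be built on a fully substituted ether carbon. A2 has no oxygen at C6 or C7, so the ketol would have to be made from the Δ5 alkene in several steps in the presence of the base-sensitive lactone, with H5 set late.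
- Comparison: the chosen strategy takes both ring B oxygens from 5 in the step that also makes ring A, and pays for it with a longer ring D sequence.

**Alternative 2:** Ring C is cut at O–C9 and traced to the 3,5-dimethylphenol A3, which carries the complete ring D and C13. In the forward step an aryl-iodine diacetate oxidant in a fluorinated alcohol dearomatises the phenol, and the C13 hydroxyl attacks the para carbon to give spiro-dienone A4.
- For: rings B, C and D, the C6 carbonyl and the quaternary C9 arise in one mild step, and C13 is set in a small fragment. It is clearly shorter to the spiro ether than the chosen route.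
- Against: in A4 the two enone arms are equivalent, so C9 is not yet a stereocentre. It becomes one only when ring A is annulated on one arm, and the choice of arm and face would be left to C13, four bonds away. Ring A would still need the same C1–C10 and C4–C5 bonds, now on a dienone with no handle for a chiral catalyst.
- Comparison: the chosen route fixes C10 first by catalyst and then derives C5, C8 and C9 from the rigid decalin.

**Alternative 3:** Ring C is cut at C11–C12 and O–C9 and traced to the 9-methylene decalin A5. In the forward step a carboxymethyl radical, generated from the solvent acid by a trivalent manganese carboxylate oxidant, adds to C11; the oxidised C9 centre is captured by the carboxylate to give spirolactone A6.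
- For: two bonds and the C9–O centre form in one step from bulk reagents. A radical addition is less sensitive to the neopentyl hindrance at C11 than the anionic epoxide opening of step 10, so on that bond it is the stronger plan.
- Against: oxidation of the C9 radical gives a cation beside the quaternary C10, which can migrate a methyl group or eliminate, and the Δ5 alkene competes for radical and oxidant. A6 has a carbonyl at C13, so two different carbon arms would have to be added there with no control of configuration. The ring B oxygens are again missing.
- Comparison: the chosen route reaches C13 with defined configuration and has the ring B oxygens from the start.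

Key step: step 2

Assumption: the absolute sense of the two catalyst-controlled steps (2 and 11) is written for the (R)-prolinol-derived oxazaborolidinium salt and the (R,R)-bishydroxamic acid ligand according to their usual facial models; both are available as either antipode, so an opposite sense would be corrected by exchanging the antipode with no other change.

## Route

**Step 1**
Reactants: 1 mesityl oxide; 2 triisopropylsilyl triflate
Product: 4 2-(triisopropylsilyloxy)-4-methylpenta-1,3-diene, via lithium dienolate 3 (not isolated)
Conditions: LDA, THF, −78 °C; then 2, −78 to 0 °C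
Reagents that add atoms: none
Why: Kinetic deprotonation of the methyl group next to the carbonyl gives the cross-conjugated lithium dienolate, and O-silylation fixes it as the 2-silyloxy diene (kinetic enol silylation); an amine base with the silyl triflate would risk γ-deprotonation to the linear dienol ether.

**Step 2**
Reactants: 5 2,6-dimethyl-1,4-benzoquinone; 4 2-(triisopropylsilyloxy)-4-methylpenta-1,3-diene
Product: 6 (4aR,8aS)-2,5,5,8a-tetramethyl-7-(triisopropylsilyloxy)-4a,5,8,8a-tetrahydronaphthalene-1,4-dione (cis-fused; labdane C5 R and C10 S)
Conditions: B-o-tolyl oxazaborolidine of (R)-α,α-diphenylprolinol (20 mol%), HN(SO2CF3)2 (18 mol%), CH2Cl2, −78 to −40 °C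
Reagents that add atoms: none
Why: The protonated oxazaborolidine binds the C6 carbonyl oxygen, the one flanked by two C–H, through the lone pair syn to one of them, with a C–H···O contact to the ring oxygen of the catalyst; this makes the methyl-bearing β-carbon C10 the electrophilic site. The nucleophilic CH2 end of 4 bonds to C10 and the C5 enolate carbon closes on the CMe2 end, either as a concerted asynchronous [4+2] cycloaddition or, at the limit, as Mukaiyama–Michael addition followed by closure of the boron enolate on the silyloxyallyl cation. The closest known type is the oxazaborolidinium-catalysed Diels–Alder reaction of 1,4-benzoquinones with 2-silyloxy-1,3-dienes. Ring A closes as the six-membered ring of the cycloaddition, with C1–C10 and C4–C5 formed suprafacially on both partners. C10 is set by the catalyst, whose phenyl group covers one face of the bound C5=C10 bond; the two quinone double bonds are equivalent by the twofold axis, so face selection alone fixes the enantiomer. C5 follows from suprafacial addition and is cis to C20; it is corrected in step 4. Regioselectivity requires binding at C6=O and not at C9=O, which is secured because C9=O lies between two methyl-bearing carbons, and because the opposite orientation would join the CMe2 end to the methyl-bearing C10. The diene has no stereogenic end, so there is no endo or exo question.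

**Step 3**
Reactants: 6 cycloadduct
Product: 7 (4aR,8aS)-2,5,5,8a-tetramethyl-7-(trifluoromethanesulfonyloxy)-4a,5,8,8a-tetrahydronaphthalene-1,4-dione (cis enol triflate)
Conditions: CsF, PhN(SO2CF3)2, DME, rt
Reagents that add atoms: N-phenylbis(trifluoromethanesulfonimide), O=S(=O)(N(c1ccccc1)S(=O)(=O)C(F)(F)F)C(F)(F)F
Why: Fluoride cleaves the Si–O bond and the cesium enolate is trapped at once by the triflimide, a regiospecific exchange of enol silane for enol triflate at C2. Any base-induced epimerisation at C5 is of no consequence because step 4 resets that centre.

**Step 4**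
Reactants: 7 cis enol triflate
Product: 9 (4aS,8aS)-2,5,5,8a-tetramethyl-7-(trifluoromethanesulfonyloxy)-4a,5,8,8a-tetrahydronaphthalene-1,4-dione (trans-fused; H5 α), via silyl dienol ether 8 (not isolated)
Conditions: Me3SiOSO2CF3, Et3N, CH2Cl2, 0 °C; then Bu4NF, AcOH, THF, −78 °C
Reagents that add atoms: none
Why: Soft enolisation silylates the less hindered C6 carbonyl and removes its only α-hydrogen, H5, to give the linearly conjugated dienol ether 8 with C5 planar. Protodesilylation at low temperature then protonates C5 from the α-face, opposite the axial C20 methyl, so the trans fusion is set under kinetic control (kinetic protonation of an enol derivative, the classical correction of cis quinone cycloadducts).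

**Step 5**
Reactants: 9 trans ene-dione
Product: 10 (4R,4aS,8aS)-4-hydroxy-2,5,5,8a-tetramethyl-7-(trifluoromethanesulfonyloxy)-4a,5,8,8a-tetrahydronaphthalen-1(4H)-one (6β-alcohol; C9 enone kept)
Conditions: NaBH4, CeCl3·7H2O, MeOH, −78 °C
Reagents that add atoms: none
Why: Luche 1,2-reduction: only C6 has a C–H on each flank, whereas C9 lies between the quaternary C10 and the methyl-bearing C8, so hydride adds at C6, from the α-face away from the axial methyls. This differentiates the two carbonyls while their surroundings still differ; the C6 configuration is removed again in step 13.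

**Step 6**
Reactants: 10 allylic alcohol
Product: 11 6β-triethylsilyl ether of 10
Conditions: Et3SiOSO2CF3, 2,6-lutidine, CH2Cl2, 0 °C to rt
Reagents that add atoms: triethylsilyl triflate, CC[Si](CC)(CC)OS(=O)(=O)C(F)(F)F
Why: A silyl triflate with a hindered pyridine base silylates even this axial alcohol. The ether prevents allylic isomerisation during hydrogenation and keeps the 6β-oxygen from reaching across ring B to C9 or C11 once the spiro-epoxide is present.

**Step 7**
Reactants: 11 silyl ether
Product: 13 (2R,4R,4aS,8aS)-2,5,5,8a-tetramethyl-4-(triethylsilyloxy)octahydronaphthalen-1(2H)-one (9-ketone; 8α-methyl equatorial), via 8β-methyl epimer 12 (not isolated)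
Conditions: H2 (1 atm), PtO2, Li2CO3, EtOAc, rt; then NaOMe (0.2 equiv), MeOH, rt
Reagents that add atoms: none
Why: Platinum-catalysed hydrogenation saturates the enone C7=C8 bond and reduces the enol triflate to a methylene group (hydrogenolysis of enol triflates over PtO2), with Li2CO3 taking up the triflic acid. Hydrogen enters from the α-face, so C17 is first axial (12); methoxide then epimerises C8 through the C9 enolate to the equatorial 8α-methyl, which avoids the 1,3-diaxial clash with C20 and the 6β-oxygen.

**Step 8**
Reactants: 13 ketone
Product: 14 9(11)-methylene compound (exocyclic alkene in place of the C9 carbonyl)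
Conditions: Ph3PCH3Br, KOtBu, toluene, 100 °C
Reagents that add atoms: methyltriphenylphosphonium bromide, C[P+](c1ccccc1)(c1ccccc1)c1ccccc1.[Br-]
Why: Wittig methylenation under the hot alkoxide conditions used for hindered ketones. C8, the only enolisable position, is already in its stable configuration, and C6 is no longer a carbonyl.

**Step 9**
Reactants: 14 exocyclic alkene
Product: 15 9α,11-epoxide (spiro-oxirane; O α and axial; C11 β; 9R)
Conditions: mCPBA, NaHCO3, CH2Cl2, 0 °C
Reagents that add atoms: 3-chloroperbenzoic acid, OOC(=O)c1cccc(Cl)c1
Why: Peracid epoxidation from the α-face, the axial direction flanked only by H5 and H7, because the β-face is blocked by the axial C20 methyl. This gives the C9 oxygen axial and C11 equatorial, the arrangement that direct addition of a carbon nucleophile to the C9 ketone would not give.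

**Step 10**
Reactants: 15 spiro-epoxide; 16 3-methylbut-3-en-1-ol
Product: 18 9α-hydroxy diol with the side chain C11H2–C12H2–C13(=C16H2)–C14H2–C15H2OH, via dilithiated alcohol 17 (not isolated)
Conditions: 16 (3 equiv), n-BuLi (6.3 equiv), TMEDA, Et2O/hexane, 0 °C to rt; then 15, THF, 0 to 40 °C; aq. NH4Cl
Reagents that add atoms: none
Why: The dianion 17 is a 2-substituted allyl anion with identical ends, so it has no regiochemical choice. It opens the epoxide at the CH2 carbon C11 by SN2 attack, which leaves the C9–O bond and the C9 configuration untouched, and brings in C12 to C16 with the C13=C16 alkene and the C15 carbinol.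

**Step 11**
Reactants: 18 homoallylic alcohol
Product: 19 (13S)-13,16-epoxide of 18
Conditions: Zr(OtBu)4 (10 mol%), (R,R)-bishydroxamic acid ligand from trans-1,2-diaminocyclohexane (12 mol%), cumene hydroperoxide, DMPU, 4 Å sieves, toluene, 0 °C to rt
Reagents that add atoms: cumene hydroperoxide, CC(C)(OO)c1ccccc1
Why: Hydroxyl-directed asymmetric epoxidation of a homoallylic alcohol with a 1,1-disubstituted alkene by a zirconium bishydroxamate and an alkyl hydroperoxide. The primary C15 hydroxyl binds the metal and the ligand selects the alkene face, so C13 is set by the catalyst; the hindered tertiary C9 hydroxyl is the poorer ligand, and any spiro ether it forms in the flask is the product of step 12.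

**Step 12**
Reactants: 19 epoxy diol
Product: 21 (13R)-9α,13-epoxy-6β,15,16-triol, via silyl-protected spiro ether 20 (not isolated)
Conditions: camphorsulfonic acid (0.1 equiv), CH2Cl2, 0 °C; then MeOH, rt
Reagents that add atoms: none
Why: Acid-catalysed 5-exo epoxide opening: the C9 hydroxyl attacks the tertiary epoxide carbon C13 with inversion, so the (13S)-epoxide gives the (13R)-ether, closes ring C and frees the C16 carbinol. Methanol then removes the triethylsilyl group under the same acid.

**Step 13**
Reactants: 21 triol
Product: 22 (13R)-9α,13-epoxy-6-oxolabdan-15,16-olide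
Conditions: Pr4N[RuO4] (10 mol%), N-methylmorpholine N-oxide (6 equiv), 4 Å sieves, CH2Cl2/MeCN, rt
Reagents that add atoms: none
Why: Ley–Griffith oxidation: the unhindered C15 carbinol is oxidised first, its aldehyde is caught as the lactol by the neopentyl C16 hydroxyl and oxidised on to the γ-lactone with the carbonyl at C15. The axial C6 alcohol is oxidised to the ketone in the same pot.

**Step 14**
Reactants: 22 ketolactone
Product: 25 7α-hydroxy epimer of the target (7S), via trimethylsilyl enol ether 23 (not isolated), via silyloxy epoxide 24 (not isolated)
Conditions: Me3SiOSO2CF3 (1.3 equiv), Et3N, CH2Cl2, −20 to 0 °C; dimethyldioxirane, acetone, −40 °C; then citric acid, MeOH/H2O, 0 °C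
Reagents that add atoms: dimethyldioxirane, CC1(C)OO1
Why: Rubottom oxidation: soft enolisation silylates the ketone much faster than the lactone and towards C7, since an enol ether towards C5 would press the silyloxy group against the C4 methyls. The dioxirane epoxidises the enol ether and mild acid opens the silyloxy epoxide to the α-hydroxy ketone. Oxygen is expected mainly on the α-face, opposite the two axial β-methyl groups, which gives the axial 7α-alcohol; any 7β-product is already 26 and is carried on unseparated.

**Step 15**
Reactants: 25 7α-hydroxy ketone
Product: 26 (13R)-9α,13-epoxy-7β-hydroxy-6-oxolabdan-15,16-olide (target)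
Conditions: DBU (0.2 equiv), CH2Cl2, rt
Reagents that add atoms: none
Why: Base-catalysed epimerisation of the α-ketol through its enediol moves the C7 hydroxyl from the axial site, 1,3-diaxial to the C9 ether oxygen, to the equatorial 7β-site (7R). A catalytic amidine is too weak to deprotonate the lactone, so the β-alkoxy lactone and C13 are left alone; C5 should stay trans because a cis fusion would force C4 axial on ring B against the axial C9–O bond.

## Compound list

1 | mesityl oxide (4-methylpent-3-en-2-one) | CC(=O)C=C(C)C | starting material
2 | triisopropylsilyl trifluoromethanesulfonate | CC(C)[Si](C(C)C)(C(C)C)OS(=O)(=O)C(F)(F)F | starting material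
3 | lithium 4-methylpenta-1,3-dien-2-olate | C=C(O[Li])C=C(C)C | intermediate
4 | 2-(triisopropylsilyloxy)-4-methylpenta-1,3-diene | C=C(O[Si](C(C)C)(C(C)C)C(C)C)C=C(C)C | intermediate
5 | 2,6-dimethyl-1,4-benzoquinone | CC1=CC(=O)C=C(C)C1=O | starting material
6 | (4aR,8aS)-2,5,5,8a-tetramethyl-7-(triisopropylsilyloxy)-4a,5,8,8a-tetrahydronaphthalene-1,4-dione | CC1=CC(=O)[C@@H]2C(C)(C)C=C(O[Si](C(C)C)(C(C)C)C(C)C)C[C@]2(C)C1=O | intermediate
7 | (4aR,8aS)-2,5,5,8a-tetramethyl-7-(trifluoromethanesulfonyloxy)-4a,5,8,8a-tetrahydronaphthalene-1,4-dione | CC1=CC(=O)[C@@H]2C(C)(C)C=C(OS(=O)(=O)C(F)(F)F)C[C@]2(C)C1=O | intermediate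
8 | (8aS)-2,5,5,8a-tetramethyl-4-(trimethylsilyloxy)-7-(trifluoromethanesulfonyloxy)-8,8a-dihydronaphthalen-1(5H)-one | CC1=CC(O[Si](C)(C)C)=C2C(C)(C)C=C(OS(=O)(=O)C(F)(F)F)C[C@]2(C)C1=O | intermediate
9 | (4aS,8aS)-2,5,5,8a-tetramethyl-7-(trifluoromethanesulfonyloxy)-4a,5,8,8a-tetrahydronaphthalene-1,4-dione | CC1=CC(=O)[C@H]2C(C)(C)C=C(OS(=O)(=O)C(F)(F)F)C[C@]2(C)C1=O | intermediate
10 | (4R,4aS,8aS)-4-hydroxy-2,5,5,8a-tetramethyl-7-(trifluoromethanesulfonyloxy)-4a,5,8,8a-tetrahydronaphthalen-1(4H)-one | CC1=C[C@@H](O)[C@H]2C(C)(C)C=C(OS(=O)(=O)C(F)(F)F)C[C@]2(C)C1=O | intermediate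
11 | 6β-triethylsilyl ether of 10 | CC1=C[C@@H](O[Si](CC)(CC)CC)[C@H]2C(C)(C)C=C(OS(=O)(=O)C(F)(F)F)C[C@]2(C)C1=O | intermediate
12 | (2S,4R,4aS,8aS)-2,5,5,8a-tetramethyl-4-(triethylsilyloxy)octahydronaphthalen-1(2H)-one (8β-methyl) | C[C@H]1C[C@@H](O[Si](CC)(CC)CC)[C@H]2C(C)(C)CCC[C@]2(C)C1=O | intermediate
13 | (2R,4R,4aS,8aS)-2,5,5,8a-tetramethyl-4-(triethylsilyloxy)octahydronaphthalen-1(2H)-one (8α-methyl) | C[C@@H]1C[C@@H](O[Si](CC)(CC)CC)[C@H]2C(C)(C)CCC[C@]2(C)C1=O | intermediate
14 | 9(11)-methylene analogue of 13 | C[C@@H]1C[C@@H](O[Si](CC)(CC)CC)[C@H]2C(C)(C)CCC[C@]2(C)C1=C | intermediate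
15 | 9α,11-spiro-epoxide of 14 (9R) | C[C@@H]1C[C@@H](O[Si](CC)(CC)CC)[C@H]2C(C)(C)CCC[C@]2(C)[C@@]12CO2 | intermediate
16 | 3-methylbut-3-en-1-ol | CC(=C)CCO | starting material
17 | dilithiated 3-methylbut-3-en-1-ol | [Li]CC(=C)CCO[Li] | intermediate
18 | 9α-hydroxy diol with C13=C16 methylene and C15 carbinol, 6β-triethylsilyl ether | C[C@@H]1C[C@@H](O[Si](CC)(CC)CC)[C@H]2C(C)(C)CCC[C@]2(C)[C@@]1(O)CCC(=C)CCO | intermediate
19 | (13S)-13,16-epoxide of 18 | C[C@@H]1C[C@@H](O[Si](CC)(CC)CC)[C@H]2C(C)(C)CCC[C@]2(C)[C@@]1(O)CC[C@]3(CCO)CO3 | intermediate
20 | (13R)-9α,13-epoxy-15,16-diol, 6β-triethylsilyl ether | C[C@@H]1C[C@@H](O[Si](CC)(CC)CC)[C@H]2C(C)(C)CCC[C@]2(C)[C@@]12CC[C@@](CCO)(CO)O2 | intermediate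
21 | (13R)-9α,13-epoxylabdane-6β,15,16-triol | C[C@@H]1C[C@@H](O)[C@H]2C(C)(C)CCC[C@]2(C)[C@@]12CC[C@@](CCO)(CO)O2 | intermediate
22 | (13R)-9α,13-epoxy-6-oxolabdan-15,16-olide | C[C@@H]1CC(=O)[C@H]2C(C)(C)CCC[C@]2(C)[C@@]12CC[C@@]1(COC(=O)C1)O2 | intermediate
23 | Δ6 trimethylsilyl enol ether of 22 | C[C@@H]1C=C(O[Si](C)(C)C)[C@H]2C(C)(C)CCC[C@]2(C)[C@@]12CC[C@@]1(COC(=O)C1)O2 | intermediate
24 | 6α,7α-epoxide of 23 (6-trimethylsilyloxy) | C[C@@H]1[C@@H]3O[C@]3(O[Si](C)(C)C)[C@H]2C(C)(C)CCC[C@]2(C)[C@@]12CC[C@@]1(COC(=O)C1)O2 | intermediate
25 | (13R)-9α,13-epoxy-7α-hydroxy-6-oxolabdan-15,16-olide | C[C@@H]1[C@H](O)C(=O)[C@H]2C(C)(C)CCC[C@]2(C)[C@@]12CC[C@@]1(COC(=O)C1)O2 | intermediate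
26 | (13R)-9α,13-epoxy-7β-hydroxy-6-oxolabdan-15,16-olide | C[C@@H]1[C@@H](O)C(=O)[C@H]2C(C)(C)CCC[C@]2(C)[C@@]12CC[C@@]1(COC(=O)C1)O2 | target

## Step count and least certain steps

Total: 15 steps. Longest linear sequence: 15 steps, from 1; compounds 2, 5 and 16 enter as purchased materials.

**Step 2 (key step).** The diene carries a methyl group cis to the diene backbone, which disfavours the s-cis conformation, and both new bonds are made at hindered carbons. The likely failures are slow cycloaddition with competing decomposition of the catalyst, arrest after the first C–C bond as an open Michael adduct, silyl-transfer catalysis that runs the reaction without the chiral Lewis acid, and hence erosion of enantioselectivity. Fallback: quinone 5 and diene 4 are combined without chiral control, under an achiral Lewis acid such as ZnCl2 or thermally at high pressure, to give the racemic cis adduct F1. This is resolved by preparative chromatography on a chiral stationary phase, which returns to the route at 6.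

**Step 4.** Silylation may remove a proton from the C8 methyl group instead of H5, or protonation of C5 may show poor facial selectivity, leaving cis material. Fallback: starting from 7, the C5 epimers are equilibrated with a catalytic amine base under thermodynamic control. The trans isomer is removed by crystallisation and the cis portion resubmitted, which returns to the route at 9. No new compound is made.

**Step 10.** SN2 attack at C11 is neopentyl-like and may be slow, so that the basic dianion instead isomerises the epoxide to an allylic alcohol by β-elimination. Fallback: starting from 15, the epoxide is opened with LiI and acetic acid to the iodohydrin F2. A Keck radical allylation with tributyl[2-(2-hydroxyethyl)prop-2-en-1-yl]stannane F3 (made from 17 and Bu3SnCl) and AIBN in hot benzene then forms the C11–C12 bond through a primary radical that is insensitive to the hindrance, which returns to the route at 18.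

**Step 11.** The tertiary C9 hydroxyl may compete for the metal, the 1,1-disubstituted alkene may give low facial selectivity, and early cyclisation may occur on the catalyst. Fallback: starting from 15, a Sharpless route sets C13 and rejoins at 21, as follows.
- The dianion of 2-methylprop-2-en-1-ol gives allylic alcohol F4.
- Sharpless epoxidation with Ti(OiPr)4, D-(−)-diethyl tartrate and tBuOOH gives the (13R)-epoxy alcohol F5.
- Silylation with tBuPh2SiCl and imidazole gives F6.
- Camphorsulfonic acid closes ring C with inversion to F7, which has a free C14 carbinol.
- Dess–Martin oxidation gives aldehyde F8 and Wittig methylenation gives alkene F9.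
- Hydroboration with 9-BBN and oxidative work-up gives the C15 carbinol F10.
- Bu4NF removes both silyl groups and returns to the route at 21.

**Step 15 (with step 14).** The equilibrium may not lie far enough on the 7β-side, the ketol may transpose to the 7-oxo-6-hydroxy isomer, or the base may start retro-oxa-Michael opening of ring C. Fallback: starting from 25, after removal of any 26 already present, a Mitsunobu reaction with formic acid, PPh3 and diisopropyl azodicarboxylate inverts C7 to the 7β-formate F11. Mild methanolysis with KHCO3 in methanol at 0 °C removes the formyl group and returns to the route at 26.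

## Further compounds

F1 | step 2 | racemic cis cycloadduct (6 and its mirror image) | CC1=CC(=O)[C@@H]2C(C)(C)C=C(O[Si](C(C)C)(C(C)C)C(C)C)C[C@]2(C)C1=O.CC1=CC(=O)[C@H]2C(C)(C)C=C(O[Si](C(C)C)(C(C)C)C(C)C)C[C@@]2(C)C1=O
F0 | step 4 | none | none
F2 | step 10 | 9α-hydroxy-11-iodide (iodohydrin from 15) | C[C@@H]1C[C@@H](O[Si](CC)(CC)CC)[C@H]2C(C)(C)CCC[C@]2(C)[C@@]1(O)CI
F3 | step 10 | tributyl[2-(2-hydroxyethyl)prop-2-en-1-yl]stannane | CCCC[Sn](CCCC)(CCCC)CC(=C)CCO
F4 | step 11 | 9α-hydroxy allylic alcohol (C13=C14 methylene, C16 carbinol) | C[C@@H]1C[C@@H](O[Si](CC)(CC)CC)[C@H]2C(C)(C)CCC[C@]2(C)[C@@]1(O)CCC(=C)CO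
F5 | step 11 | (13R)-13,14-epoxy alcohol | C[C@@H]1C[C@@H](O[Si](CC)(CC)CC)[C@H]2C(C)(C)CCC[C@]2(C)[C@@]1(O)CC[C@@]3(CO)CO3
F6 | step 11 | tert-butyldiphenylsilyl ether of F5 | C[C@@H]1C[C@@H](O[Si](CC)(CC)CC)[C@H]2C(C)(C)CCC[C@]2(C)[C@@]1(O)CC[C@@]3(CO[Si](c4ccccc4)(c4ccccc4)C(C)(C)C)CO3
F7 | step 11 | spiro ether with free C14 carbinol and silylated C16 carbinol | C[C@@H]1C[C@@H](O[Si](CC)(CC)CC)[C@H]2C(C)(C)CCC[C@]2(C)[C@@]12CC[C@@](CO)(CO[Si](c3ccccc3)(c3ccccc3)C(C)(C)C)O2
F8 | step 11 | C14 aldehyde from F7 | C[C@@H]1C[C@@H](O[Si](CC)(CC)CC)[C@H]2C(C)(C)CCC[C@]2(C)[C@@]12CC[C@@](C=O)(CO[Si](c3ccccc3)(c3ccccc3)C(C)(C)C)O2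
F9 | step 11 | C14=C15 vinyl compound from F8 | C[C@@H]1C[C@@H](O[Si](CC)(CC)CC)[C@H]2C(C)(C)CCC[C@]2(C)[C@@]12CC[C@@](C=C)(CO[Si](c3ccccc3)(c3ccccc3)C(C)(C)C)O2
F10 | step 11 | C15 carbinol from F9 (bis-silyl ether of 21) | C[C@@H]1C[C@@H](O[Si](CC)(CC)CC)[C@H]2C(C)(C)CCC[C@]2(C)[C@@]12CC[C@@](CCO)(CO[Si](c3ccccc3)(c3ccccc3)C(C)(C)C)O2
F11 | step 15 | 7β-formate of 26 | C[C@@H]1[C@@H](OC=O)C(=O)[C@H]2C(C)(C)CCC[C@]2(C)[C@@]12CC[C@@]1(COC(=O)C1)O2
A1 | alternative 1 | prochiral spiro-cyclobutanone on the Δ5 9α,13-epoxy decalin | C[C@@H]1CC=C2C(C)(C)CCC[C@]2(C)[C@@]12CCC1(CC(=O)C1)O2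
A2 | alternative 1 | Δ5 spiro-lactone (target without the C6 and C7 oxygens) | C[C@@H]1CC=C2C(C)(C)CCC[C@]2(C)[C@@]12CC[C@@]1(COC(=O)C1)O2
A3 | alternative 2 | 3,5-dimethylphenol with the para side chain carrying ring D and the C13 hydroxyl | Cc1cc(O)cc(C)c1CC[C@@]1(COC(=O)C1)O
A4 | alternative 2 | spiro-ether cyclohexadienone (rings B, C and D) | CC1=CC(=O)C=C(C)C12CC[C@@]1(COC(=O)C1)O2
A5 | alternative 3 | Δ5 9-methylene decalin | C[C@@H]1CC=C2C(C)(C)CCC[C@]2(C)C1=C
A6 | alternative 3 | C9 spirolactone (ring C with C13 as carbonyl) | C[C@@H]1CC=C2C(C)(C)CCC[C@]2(C)[C@@]12CCC(=O)O2
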